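## Retrosynthetic overview

- The target is reached by global desilylation. The C7''–aryl bond comes from Felkin–Anh addition of a veratryl–titanium reagent to an (R)-α-aryloxy aldehyde. The C8''–O bond comes from Mitsunobu inversion of methyl L-glycerate by the dihydrobenzofuran phenol.
- The dihydrofuran ring is the only ring built; all three benzene rings are purchased. It is closed by acid-mediated, trans-selective cycloetherification of a phenol/benzylic alcohol, itself made by aryl-Grignard addition to a lactol.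
- The lactol comes from ozonolysis of an o-(pent-3-en-2-yl)phenol. Its C3–aryl bond and C3 stereocentre are made by an aromatic Claisen [3,3] rearrangement with 1,3-chirality transfer.
- The Claisen substrate is an (R)-aryl sec-allyl ether, made by Mitsunobu inversion of an (S)-allylic alcohol obtained by cross-metathesis of (S)-but-3-en-2-ol.

Assumption: (S)-but-3-en-2-ol, methyl (S)-glycerate, allyl tert-butyldiphenylsilyl ether and dihydroconiferyl alcohol are taken as purchasable. TBDPS = tert-butyldiphenylsilyl.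

## Route

**Step 1**
Reactants: 1, 4-(3-hydroxypropyl)-2-methoxyphenol (dihydroconiferyl alcohol)
Product: 2, 4-{3-[(TBDPS)oxy]propyl}-2-methoxyphenol
Conditions: TBDPSCl (1.05 equiv), imidazole, CH2Cl2, 0 °C → rt; K2CO3/MeOH wash
Reagents that add atoms: TBDPSCl, CC(C)(C)[Si](Cl)(c1ccccc1)c1ccccc1
Why: Selective silylation: the bulky silyl chloride takes the unhindered primary alcohol far faster than the hydrogen-bonded ortho-methoxy phenol, and any aryl silyl ether is cleaved in the basic wash.

**Step 2**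
Reactants: 3, (S)-but-3-en-2-ol; 4, allyl tert-butyldiphenylsilyl ether
Product: 5, (2S,3E)-5-[(TBDPS)oxy]pent-3-en-2-ol
Conditions: Grubbs II (3 mol %, achiral), 3 (2.5 equiv), CH2Cl2, 40 °C
Reagents that add atoms: none (both partners are listed reactants; ethylene is lost)
Why: Olefin cross-metathesis of a type I allyl ether with a type II secondary allylic alcohol gives the E-alkene without touching the carbinol stereocentre.

**Step 3**
Reactants: 2; 5
Product: 6, tert-butyl{3-[4-({(2R,3E)-5-[(TBDPS)oxy]pent-3-en-2-yl}oxy)-3-methoxyphenyl]propoxy}diphenylsilane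
Conditions: PPh3, DIAD, THF, 0 °C → rt
Reagents that add atoms: none
Why: Mitsunobu etherification: the phenol displaces the activated secondary allylic alcohol by SN2 with inversion (S → R), and no other free OH is present.

**Step 4 (key step)**
Reactants: 6
Product: 7, 2-{(2S,3E)-1-[(TBDPS)oxy]pent-3-en-2-yl}-4-{3-[(TBDPS)oxy]propyl}-6-methoxyphenol
Conditions: PhNEt2, 175 °C, sealed tube
Reagents that add atoms: none
Why: Aromatic Claisen [3,3] rearrangement to the only free ortho position; a chair transition state with the methyl pseudo-equatorial relays the (R) C–O stereocentre suprafacially into the new (S) benzylic C–C stereocentre (future C3), and rearomatisation makes it irreversible.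

**Step 5**
Reactants: 7
Product: 8, (3S)-3-{[(TBDPS)oxy]methyl}-5-{3-[(TBDPS)oxy]propyl}-7-methoxy-2,3-dihydro-1-benzofuran-2-ol (anomer mixture)
Conditions: O3, CH2Cl2/MeOH, −78 °C (Sudan III end-point); then PPh3, −78 °C → rt
Reagents that add atoms: ozone, [O-][O+]=O
Why: Ozonolysis with reductive work-up cleaves the propenyl group (the alkene reacts far faster than the arenes at −78 °C), and the ortho phenol traps the aldehyde as a lactol, which shields the α-aryl stereocentre from enolisation.

**Step 6**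
Reactants: 9, 4-bromo-2,6-dimethoxyphenol
Product: 10, 5-bromo-1,3-dimethoxy-2-(methoxymethoxy)benzene
Conditions: MOMCl, i-Pr2NEt, CH2Cl2, 0 °C → rt
Reagents that add atoms: chloromethyl methyl ether, COCCl
Why: Simple O-alkylation of an acidic phenol; MOM survives Grignard formation and is removed in the acidic ring closure.

**Step 7**
Reactants: 8; 10
Product: 11, 2-{(2S)-1-[(TBDPS)oxy]-3-hydroxy-3-[3,5-dimethoxy-4-(methoxymethoxy)phenyl]propan-2-yl}-4-{3-[(TBDPS)oxy]propyl}-6-methoxyphenol (both carbinol epimers)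
Conditions: 10, Mg, THF, 50 °C; then 8, THF, 0 °C → rt (3 equiv ArMgBr)
Reagents that add atoms: none beyond 10, used as its Grignard reagent, COCOc1c(OC)cc([Mg]Br)cc1OC
Why: Grignard addition to a lactol through its ring-opened magnesium phenoxide–aldehyde; the carbinol configuration does not matter because it is erased in step 8.

**Step 8**
Reactants: 11
Product: 12, 4-[(2R,3S)-3-{[(TBDPS)oxy]methyl}-5-{3-[(TBDPS)oxy]propyl}-7-methoxy-2,3-dihydro-1-benzofuran-2-yl]-2,6-dimethoxyphenol
Conditions: HCl (about 1 M) in MeOH/THF, rt → 40 °C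
Reagents that add atoms: none
Why: Acid removes the MOM group and ionises the benzylic alcohol to a p-quinone-methide-type cation, which the ortho phenol captures (cycloetherification); the ring closure is reversible, so the C3 substituent dictates the thermodynamically preferred trans (2R) product, while TBDPS ethers tolerate the conditions.

**Step 9**
Reactants: 13, methyl (S)-2,3-dihydroxypropanoate (methyl L-glycerate)
Product: 14, methyl (2S)-3-[(TBDPS)oxy]-2-hydroxypropanoate
Conditions: TBDPSCl (1.0 equiv), imidazole, CH2Cl2, −10 → 0 °C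
Reagents that add atoms: TBDPSCl, CC(C)(C)[Si](Cl)(c1ccccc1)c1ccccc1
Why: Sterically controlled silylation of the primary hydroxyl over the secondary α-hydroxy ester; the stereocentre is untouched.

**Step 10**
Reactants: 12; 14
Product: 15, methyl (2R)-3-[(TBDPS)oxy]-2-{4-[(2R,3S)-3-{[(TBDPS)oxy]methyl}-5-{3-[(TBDPS)oxy]propyl}-7-methoxy-2,3-dihydro-1-benzofuran-2-yl]-2,6-dimethoxyphenoxy}propanoate
Conditions: PPh3, DIAD, THF, 0 °C → rt
Reagents that add atoms: none
Why: Mitsunobu reaction of the only free OH (the acidic 2,6-dimethoxyphenol) with the α-hydroxy ester gives the aryl ether with clean SN2 inversion (S → R), which sets C8''.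

**Step 11**
Reactants: 15
Product: 16, (2R)-3-[(TBDPS)oxy]-2-{4-[(2R,3S)-3-{[(TBDPS)oxy]methyl}-5-{3-[(TBDPS)oxy]propyl}-7-methoxy-2,3-dihydro-1-benzofuran-2-yl]-2,6-dimethoxyphenoxy}propanal
Conditions: DIBAL-H (1.1 equiv), CH2Cl2, −78 °C; Rochelle salt; used directly
Reagents that add atoms: none
Why: Partial ester reduction: the α-aryloxy group stabilises the tetrahedral aluminate at −78 °C, so the aldehyde appears only on work-up and the α-stereocentre is not epimerised.

**Step 12**
Reactants: 16; 17, 4-bromo-1,2-dimethoxybenzene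
Product: 18, (1S,2R)-3-[(TBDPS)oxy]-2-{4-[(2R,3S)-3-{[(TBDPS)oxy]methyl}-5-{3-[(TBDPS)oxy]propyl}-7-methoxy-2,3-dihydro-1-benzofuran-2-yl]-2,6-dimethoxyphenoxy}-1-(3,4-dimethoxyphenyl)propan-1-ol
Conditions: 17, n-BuLi, THF, −78 °C; ClTi(Oi-Pr)3; then 16, −78 → −20 °C
Reagents that add atoms: none beyond 17, used as (3,4-dimethoxyphenyl)titanium triisopropoxide, COc1ccc([Ti](OC(C)C)(OC(C)C)OC(C)C)cc1OC
Why: Non-chelating organotitanium 1,2-addition under Felkin–Anh control: the aryl group attacks anti to the α-aryloxy substituent of the (R)-aldehyde, giving the anti (erythro) 7''S,8''R alcohol.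

**Step 13**
Reactants: 18
Product: 19, (1S,2R)-1-(3,4-dimethoxyphenyl)-2-{4-[(2R,3S)-3-(hydroxymethyl)-5-(3-hydroxypropyl)-7-methoxy-2,3-dihydro-1-benzofuran-2-yl]-2,6-dimethoxyphenoxy}propane-1,3-diol
Conditions: TBAF (AcOH-buffered), THF, rt
Reagents that add atoms: none
Why: Fluoride-mediated cleavage of all three primary TBDPS ethers under near-neutral conditions, which leaves the acid-sensitive benzylic alcohol, the β-aryl ether and the dihydrobenzofuran untouched.

## Compound list

1 | 4-(3-hydroxypropyl)-2-methoxyphenol | COc1cc(CCCO)ccc1O | starting material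
2 | 4-{3-[(TBDPS)oxy]propyl}-2-methoxyphenol | COc1cc(CCCO[Si](c2ccccc2)(c2ccccc2)C(C)(C)C)ccc1O | intermediate
3 | (S)-but-3-en-2-ol | C[C@H](O)C=C | starting material
4 | allyl tert-butyldiphenylsilyl ether | C=CCO[Si](c1ccccc1)(c1ccccc1)C(C)(C)C | starting material
5 | (2S,3E)-5-[(TBDPS)oxy]pent-3-en-2-ol | C[C@H](O)/C=C/CO[Si](c1ccccc1)(c1ccccc1)C(C)(C)C | intermediate
6 | (2R,3E)-aryl pentenyl ether | C[C@@H](Oc1ccc(CCCO[Si](c2ccccc2)(c2ccccc2)C(C)(C)C)cc1OC)/C=C/CO[Si](c1ccccc1)(c1ccccc1)C(C)(C)C | intermediate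
7 | (2S,3E)-o-pentenyl phenol (Claisen product) | C/C=C/[C@H](CO[Si](c1ccccc1)(c1ccccc1)C(C)(C)C)c1cc(CCCO[Si](c2ccccc2)(c2ccccc2)C(C)(C)C)cc(OC)c1O | intermediate
8 | (3S)-lactol (C2 anomers) | OC1Oc2c(OC)cc(CCCO[Si](c3ccccc3)(c3ccccc3)C(C)(C)C)cc2[C@H]1CO[Si](c1ccccc1)(c1ccccc1)C(C)(C)C | intermediate
9 | 4-bromo-2,6-dimethoxyphenol | COc1cc(Br)cc(OC)c1O | starting material
10 | 5-bromo-1,3-dimethoxy-2-(methoxymethoxy)benzene | COCOc1c(OC)cc(Br)cc1OC | intermediate
11 | (2S)-phenol/benzylic alcohol diol (carbinol epimers) | COCOc1c(OC)cc(C(O)[C@H](CO[Si](c2ccccc2)(c2ccccc2)C(C)(C)C)c2cc(CCCO[Si](c3ccccc3)(c3ccccc3)C(C)(C)C)cc(OC)c2O)cc1OC | intermediate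
12 | (2R,3S)-trans-dihydrobenzofuran phenol | COc1cc([C@@H]2Oc3c(OC)cc(CCCO[Si](c4ccccc4)(c4ccccc4)C(C)(C)C)cc3[C@H]2CO[Si](c2ccccc2)(c2ccccc2)C(C)(C)C)cc(OC)c1O | intermediate
13 | methyl (S)-2,3-dihydroxypropanoate | COC(=O)[C@@H](O)CO | starting material
14 | methyl (2S)-3-[(TBDPS)oxy]-2-hydroxypropanoate | COC(=O)[C@@H](O)CO[Si](c1ccccc1)(c1ccccc1)C(C)(C)C | intermediate
15 | (2R)-α-aryloxy ester | COC(=O)[C@@H](CO[Si](c1ccccc1)(c1ccccc1)C(C)(C)C)Oc1c(OC)cc([C@@H]2Oc3c(OC)cc(CCCO[Si](c4ccccc4)(c4ccccc4)C(C)(C)C)cc3[C@H]2CO[Si](c2ccccc2)(c2ccccc2)C(C)(C)C)cc1OC | intermediate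
16 | (2R)-α-aryloxy aldehyde | O=C[C@@H](CO[Si](c1ccccc1)(c1ccccc1)C(C)(C)C)Oc1c(OC)cc([C@@H]2Oc3c(OC)cc(CCCO[Si](c4ccccc4)(c4ccccc4)C(C)(C)C)cc3[C@H]2CO[Si](c2ccccc2)(c2ccccc2)C(C)(C)C)cc1OC | intermediate
17 | 4-bromo-1,2-dimethoxybenzene | COc1ccc(Br)cc1OC | starting material
18 | tris-TBDPS derivative of the target (1S,2R; 2R,3S) | COc1ccc([C@H](O)[C@@H](CO[Si](c2ccccc2)(c2ccccc2)C(C)(C)C)Oc2c(OC)cc([C@@H]3Oc4c(OC)cc(CCCO[Si](c5ccccc5)(c5ccccc5)C(C)(C)C)cc4[C@H]3CO[Si](c3ccccc3)(c3ccccc3)C(C)(C)C)cc2OC)cc1OC | intermediate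
19 | (1S,2R)-1-(3,4-dimethoxyphenyl)-2-{4-[(2R,3S)-3-(hydroxymethyl)-5-(3-hydroxypropyl)-7-methoxy-2,3-dihydro-1-benzofuran-2-yl]-2,6-dimethoxyphenoxy}propane-1,3-diol | COc1ccc([C@H](O)[C@@H](CO)Oc2c(OC)cc([C@@H]3Oc4c(OC)cc(CCCO)cc4[C@H]3CO)cc2OC)cc1OC | target

## Summary

Total steps: 13.
Longest linear sequence: 10 steps (1 → 3 → 4 → 5 → 7 → 8 → 10 → 11 → 12 → 13, from dihydroconiferyl alcohol).

Three steps most likely to fail:

1. **Step 4 (Claisen).** Risks are incomplete chirality transfer (Z-alkene or ionisation pathway) and abnormal Claisen isomerisation of the product. Fallback: accept partly or fully racemic 7 and use the L-glycerate unit installed in step 10 as an internal resolving handle, separating the diastereomers of 15 by chromatography or crystallisation. If the ee loss comes instead from SN2′ leakage in step 3, build ether 6 from ethyl (S)-lactate (Mitsunobu, DIBAL/Wittig, DIBAL, silylation), where allylic transposition is impossible.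

2. **Step 7 (aryl-Grignard on the lactol).** The basic reagent can epimerise C3 or eliminate silanolate from the ring-opened α-aryl-β-silyloxy aldehyde. Fallback: replace the stoichiometric organometallic with a Rh(I)-catalysed 1,2-addition of the corresponding arylboronic acid (from 10) to the lactol/aldehyde under near-neutral aqueous conditions, then the same acid cyclisation.

3. **Step 12 (Felkin–Anh aryl addition).** The erythro:threo ratio may be modest if chelation by the aryloxy or ortho-methoxy oxygens competes. Fallback: oxidise the epimer mixture to the aryl ketone (Dess–Martin) and set C7'' by chelation-controlled hydride reduction (Zn(BH4)2), which also delivers the erythro alcohol, before desilylation.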